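**Plan**
- Retrosynthesis: the aryl benzyl ether is removed last. The pyranone is opened at O1–C2 to an ortho-hydroxyaryl ynone, and its C4 carbonyl is traced back to a silyl-protected carbinol.
- Ring A is cut at C5–C6, C4a–C8a and C8–C8a into a terminal alkyne (C4a, C5), one CO (C8a) and a methoxy(1-methoxyvinyl)carbene complex of chromium (C6, C7, C8). This is possible because on ring A the C8a oxygen (O1) is para to the C6 methoxy group, with the C7 methoxy group beside it: a 4-methoxyphenol.
- The skipped diyne is cut at the carbinol–alkyne bond (lithium acetylide plus 3-(trimethylsilyl)propynal) and at the benzylic CH2–CH2 bond (benzylic bromide plus lithiated 1-(trimethylsilyl)propyne).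
- Forward order: side-chain alkyne, then diyne, then ring A by benzannulation, then the pyranone ring by 6-endo closure, then debenzylation.
- Stereochemistry: the target has no stereocentre. The carbinol carbon is carried as a racemate and disappears on oxidation to the C4 ketone.

Key step: step 9

Remark: the free 3-hydroxy group of the side-chain arene is carried as a benzyl ether throughout, because it must survive organolithium, fluoride, oxidant and amine steps and can be released last by hydrogenolysis.

**Route**

Step 1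
Reactants: 1 3-(benzyloxy)-4-methoxybenzaldehyde
Product: 2 [3-(benzyloxy)-4-methoxyphenyl]methanol
Conditions: NaBH4, MeOH, 0 °C to rt
Reagents that add atoms: none
Why: Borohydride reduction of an aryl aldehyde to the benzylic alcohol is routine and leaves both aryl ethers untouched (NaBH4 carbonyl reduction).

Step 2
Reactants: 2 [3-(benzyloxy)-4-methoxyphenyl]methanol
Product: 3 2-(benzyloxy)-4-(bromomethyl)-1-methoxybenzene
Conditions: PBr3, CH2Cl2, 0 °C; used crude
Reagents that add atoms: phosphorus tribromide, BrP(Br)Br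
Why: Bromination of an electron-rich benzylic alcohol with PBr3 (substitution via the phosphite ester) is standard, and the labile bromide should be taken on without chromatography.

Step 3
Reactants: 3 2-(benzyloxy)-4-(bromomethyl)-1-methoxybenzene, 4 1-(trimethylsilyl)propyne
Product: 6 {4-[3-(benzyloxy)-4-methoxyphenyl]but-1-yn-1-yl}trimethylsilane, via 3-lithio-1-(trimethylsilyl)propyne 5 (not isolated)
Conditions: 4, n-BuLi, THF, −78 °C; then 3, −78 °C to rt
Reagents that add atoms: none
Why: Propargylic lithiation of 1-(trimethylsilyl)propyne followed by SN2 alkylation with a benzylic bromide is a standard three-carbon homologation, the silyl group directing attack through the propargylic rather than the allenic terminus.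

Step 4
Reactants: 6 {4-[3-(benzyloxy)-4-methoxyphenyl]but-1-yn-1-yl}trimethylsilane
Product: 7 2-(benzyloxy)-4-(but-3-yn-1-yl)-1-methoxybenzene
Conditions: K2CO3 (cat.), MeOH, rt
Reagents that add atoms: none
Why: Carbonate-catalysed methanolysis of a C(sp)–SiMe3 bond is routine protodesilylation and touches neither ether.

Step 5
Reactants: 7 2-(benzyloxy)-4-(but-3-yn-1-yl)-1-methoxybenzene, 8 3-(trimethylsilyl)propynal
Product: 10 racemic 7-[3-(benzyloxy)-4-methoxyphenyl]-1-(trimethylsilyl)hepta-1,4-diyn-3-ol, via lithium 4-[3-(benzyloxy)-4-methoxyphenyl]but-1-yn-1-ide 9 (not isolated)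
Conditions: 7, n-BuLi, THF, −78 °C; then 8, −78 °C; aq. NH4Cl
Reagents that add atoms: none
Why: 1,2-Addition of a lithium acetylide to an ynal is a standard carbonyl alkynylation; the new carbinol centre forms without control as a racemate, which is acceptable because it is oxidised later.

Step 6
Reactants: 10 racemic 7-[3-(benzyloxy)-4-methoxyphenyl]-1-(trimethylsilyl)hepta-1,4-diyn-3-ol
Product: 11 racemic tert-butyl({7-[3-(benzyloxy)-4-methoxyphenyl]-1-(trimethylsilyl)hepta-1,4-diyn-3-yl}oxy)dimethylsilane
Conditions: TBSCl, imidazole, DMF, rt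
Reagents that add atoms: tert-butyldimethylsilyl chloride, CC(C)(C)[Si](C)(C)Cl
Why: Imidazole-promoted silylation of a secondary alcohol is standard TBS protection and masks the doubly propargylic carbinol for the organometallic step.

Step 7
Reactants: 11 racemic tert-butyl({7-[3-(benzyloxy)-4-methoxyphenyl]-1-(trimethylsilyl)hepta-1,4-diyn-3-yl}oxy)dimethylsilane
Product: 12 racemic 7-[3-(benzyloxy)-4-methoxyphenyl]-3-(tert-butyldimethylsilyloxy)hepta-1,4-diyne
Conditions: K2CO3 (cat.), MeOH, 0 °C to rt
Reagents that add atoms: none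
Why: Carbonate in methanol cleaves the alkynyl C–Si bond selectively while the O-silyl ether is stable (chemoselective protodesilylation), and the short, cold reaction should avoid base-induced isomerisation of the skipped diyne.

Step 8
Reactants: 13 methyl vinyl ether, 14 chromium hexacarbonyl
Product: 17 pentacarbonyl[methoxy(1-methoxyvinyl)carbene]chromium, via 1-methoxyvinyllithium 15 (not isolated), via lithium pentacarbonyl(2-methoxyacryloyl)chromate 16 (not isolated)
Conditions: 13, t-BuLi, THF, −78 to 0 °C; Cr(CO)6, THF, −78 °C to rt; evaporate; MeOTf, CH2Cl2, 0 °C; used fresh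
Reagents that add atoms: methyl trifluoromethanesulfonate, COS(=O)(=O)C(F)(F)F
Why: This is the Fischer carbene synthesis: α-lithiation of the vinyl ether, addition of the vinyllithium to a CO ligand of Cr(CO)6 and hard O-methylation of the acylchromate follow the standard route to alkenyl(methoxy)carbene complexes of zerovalent chromium.

Step 9
Reactants: 12 racemic 7-[3-(benzyloxy)-4-methoxyphenyl]-3-(tert-butyldimethylsilyloxy)hepta-1,4-diyne, 17 pentacarbonyl[methoxy(1-methoxyvinyl)carbene]chromium
Product: 19 racemic 2-{5-[3-(benzyloxy)-4-methoxyphenyl]-1-(tert-butyldimethylsilyloxy)pent-2-yn-1-yl}-4,5-dimethoxyphenol, via tricarbonylchromium arene complex 18 (not isolated)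
Conditions: 17 (1.3 equiv), THF (0.05 M), 50 °C, Ar; then air, Et2O, rt
Reagents that add atoms: none
Why: Proposed new method: thermal loss of one CO from 17 frees a site on zerovalent chromium, the terminal alkyne of 12 inserts with its CH carbon bonding to the carbene carbon (C5–C6), CO insertion gives a chromium-bound dienylketene (C4a–C8a), and 6π electrocyclisation onto the vinyl CH2 (C8–C8a) followed by enolisation should deliver the phenol as its Cr(CO)3 complex 18, from which air removes the metal. The closest known reaction type is the Dötz benzannulation of cyclic 1-alkoxyalkenyl(methoxy)carbene chromium complexes (dihydropyranyl and glycal-derived) with terminal alkynes; what is unproven is the acyclic 1-methoxyvinyl complex and a skipped diyne as the partner. Ring A is the only ring closed, by electrocyclisation of the ketene. No stereocentre is created: the carbinol centre of 12 is untouched and stays racemic, and the planar chirality of 18 vanishes on decomplexation. The step needs the branched alkyne carbon to end next to the CO-derived carbon and the terminal triple bond to react in preference to the internal one; both rest on sterics, the internal alkyne being flanked by the silyloxy-bearing carbon, and the single sp3 carbon between the two alkynes is too short for an intramolecular second insertion.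

Step 10
Reactants: 19 racemic 2-{5-[3-(benzyloxy)-4-methoxyphenyl]-1-(tert-butyldimethylsilyloxy)pent-2-yn-1-yl}-4,5-dimethoxyphenol
Product: 20 racemic 2-{5-[3-(benzyloxy)-4-methoxyphenyl]-1-hydroxypent-2-yn-1-yl}-4,5-dimethoxyphenol
Conditions: TBAF, AcOH, THF, 0 °C to rt
Reagents that add atoms: none
Why: Fluoride cleavage of the O–Si bond is standard silyl ether deprotection, and buffering with acetic acid keeps the electron-rich phenol away from basic fluoride.

Step 11
Reactants: 20 racemic 2-{5-[3-(benzyloxy)-4-methoxyphenyl]-1-hydroxypent-2-yn-1-yl}-4,5-dimethoxyphenol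
Product: 21 5-[3-(benzyloxy)-4-methoxyphenyl]-1-(2-hydroxy-4,5-dimethoxyphenyl)pent-2-yn-1-one
Conditions: activated MnO2, CH2Cl2, rt
Reagents that add atoms: none
Why: Activated MnO2 oxidises benzylic and propargylic carbinols selectively, also in ortho-hydroxyaryl carbinols, so the conjugated ynone should form and the racemic stereocentre is removed (heterogeneous MnO2 oxidation).

Step 12
Reactants: 21 5-[3-(benzyloxy)-4-methoxyphenyl]-1-(2-hydroxy-4,5-dimethoxyphenyl)pent-2-yn-1-one
Product: 23 2-{2-[3-(benzyloxy)-4-methoxyphenyl]ethyl}-6,7-dimethoxy-4H-chromen-4-one, via β-(diethylamino)enone 22 (not isolated)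
Conditions: Et2NH, EtOH, rt then 60 °C
Reagents that add atoms: none
Why: Conjugate addition of the secondary amine to the ynone gives a β-amino enone whose β-carbon is the only electrophilic site left, so the phenol should close the pyranone by 6-endo addition–elimination and avoid the 5-exo aurone pathway (amine-mediated chromone synthesis from ortho-hydroxyaryl ynones).

Step 13
Reactants: 23 2-{2-[3-(benzyloxy)-4-methoxyphenyl]ethyl}-6,7-dimethoxy-4H-chromen-4-one
Product: 24 2-[2-(3-hydroxy-4-methoxyphenyl)ethyl]-6,7-dimethoxy-4H-chromen-4-one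
Conditions: H2 (1 atm), 10% Pd/C, EtOAc/MeOH, rt
Reagents that add atoms: none
Why: Hydrogenolysis of an aryl benzyl ether over palladium is faster than reduction of the chromone C2–C3 double bond at balloon pressure, so the reaction is stopped once the ether is consumed (catalytic O-debenzylation).

**Compound list**

1 | 3-(benzyloxy)-4-methoxybenzaldehyde | COc1ccc(C=O)cc1OCc1ccccc1 | starting material
2 | [3-(benzyloxy)-4-methoxyphenyl]methanol | COc1ccc(CO)cc1OCc1ccccc1 | intermediate
3 | 2-(benzyloxy)-4-(bromomethyl)-1-methoxybenzene | COc1ccc(CBr)cc1OCc1ccccc1 | intermediate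
4 | 1-(trimethylsilyl)propyne | CC#C[Si](C)(C)C | starting material
5 | 3-lithio-1-(trimethylsilyl)propyne | [Li]CC#C[Si](C)(C)C | intermediate
6 | {4-[3-(benzyloxy)-4-methoxyphenyl]but-1-yn-1-yl}trimethylsilane | COc1ccc(CCC#C[Si](C)(C)C)cc1OCc1ccccc1 | intermediate
7 | 2-(benzyloxy)-4-(but-3-yn-1-yl)-1-methoxybenzene | COc1ccc(CCC#C)cc1OCc1ccccc1 | intermediate
8 | 3-(trimethylsilyl)propynal | C[Si](C)(C)C#CC=O | starting material
9 | lithium 4-[3-(benzyloxy)-4-methoxyphenyl]but-1-yn-1-ide | [Li]C#CCCc1ccc(OC)c(OCc2ccccc2)c1 | intermediate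
10 | racemic 7-[3-(benzyloxy)-4-methoxyphenyl]-1-(trimethylsilyl)hepta-1,4-diyn-3-ol | C[Si](C)(C)C#CC(O)C#CCCc1ccc(OC)c(OCc2ccccc2)c1 | intermediate
11 | racemic tert-butyl({7-[3-(benzyloxy)-4-methoxyphenyl]-1-(trimethylsilyl)hepta-1,4-diyn-3-yl}oxy)dimethylsilane | C[Si](C)(C)C#CC(O[Si](C)(C)C(C)(C)C)C#CCCc1ccc(OC)c(OCc2ccccc2)c1 | intermediate
12 | racemic 7-[3-(benzyloxy)-4-methoxyphenyl]-3-(tert-butyldimethylsilyloxy)hepta-1,4-diyne | C#CC(O[Si](C)(C)C(C)(C)C)C#CCCc1ccc(OC)c(OCc2ccccc2)c1 | intermediate
13 | methyl vinyl ether | COC=C | starting material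
14 | chromium hexacarbonyl | O=C=[Cr](=C=O)(=C=O)(=C=O)(=C=O)=C=O | starting material
15 | 1-methoxyvinyllithium | [Li]C(=C)OC | intermediate
16 | lithium pentacarbonyl(2-methoxyacryloyl)chromate | [Li+].[O-]C(C(=C)OC)=[Cr](=C=O)(=C=O)(=C=O)(=C=O)=C=O | intermediate
17 | pentacarbonyl[methoxy(1-methoxyvinyl)carbene]chromium | COC(C(=C)OC)=[Cr](=C=O)(=C=O)(=C=O)(=C=O)=C=O | intermediate
18 | tricarbonyl(η6-arene)chromium complex of phenol 19 (metal on ring A, drawn as a dot-joined Cr(CO)3 unit) | COc1cc(O)c(C(O[Si](C)(C)C(C)(C)C)C#CCCc2ccc(OC)c(OCc3ccccc3)c2)cc1OC.O=C=[Cr](=C=O)=C=O | intermediate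
19 | racemic 2-{5-[3-(benzyloxy)-4-methoxyphenyl]-1-(tert-butyldimethylsilyloxy)pent-2-yn-1-yl}-4,5-dimethoxyphenol | COc1cc(O)c(C(O[Si](C)(C)C(C)(C)C)C#CCCc2ccc(OC)c(OCc3ccccc3)c2)cc1OC | intermediate
20 | racemic 2-{5-[3-(benzyloxy)-4-methoxyphenyl]-1-hydroxypent-2-yn-1-yl}-4,5-dimethoxyphenol | COc1cc(O)c(C(O)C#CCCc2ccc(OC)c(OCc3ccccc3)c2)cc1OC | intermediate
21 | 5-[3-(benzyloxy)-4-methoxyphenyl]-1-(2-hydroxy-4,5-dimethoxyphenyl)pent-2-yn-1-one | COc1cc(O)c(C(=O)C#CCCc2ccc(OC)c(OCc3ccccc3)c2)cc1OC | intermediate
22 | 5-[3-(benzyloxy)-4-methoxyphenyl]-3-(diethylamino)-1-(2-hydroxy-4,5-dimethoxyphenyl)pent-2-en-1-one (drawn as the E isomer; either geometry should cyclise) | CCN(CC)/C(CCc1ccc(OC)c(OCc2ccccc2)c1)=C/C(=O)c1cc(OC)c(OC)cc1O | intermediate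
23 | 2-{2-[3-(benzyloxy)-4-methoxyphenyl]ethyl}-6,7-dimethoxy-4H-chromen-4-one | COc1ccc(CCc2cc(=O)c3cc(OC)c(OC)cc3o2)cc1OCc1ccccc1 | intermediate
24 | 2-[2-(3-hydroxy-4-methoxyphenyl)ethyl]-6,7-dimethoxy-4H-chromen-4-one | COc1ccc(CCc2cc(=O)c3cc(OC)c(OC)cc3o2)cc1O | target

**Step count**

Total: 13 steps. Longest linear sequence: 12 steps (steps 1–7, then 9–13); step 8 is the one-step branch that supplies the carbene complex.

**Steps most likely to fail**

1. Step 9 (benzannulation). The alkyne may insert at the internal instead of the terminal triple bond, the vinylcarbene or ketene intermediate may divert to cyclopentannulation or furan formation, or the carbene complex may decompose thermally before it takes up the alkyne. The fallback uses known chemistry, gives up the benzannulation and buys ring A ready-made; it sets out from alkyne 7 and comes back to the route at diol 20. Commercial 2-hydroxy-4,5-dimethoxybenzaldehyde F1 is silylated (TBSCl, imidazole, DMF) to 2-(tert-butyldimethylsilyloxy)-4,5-dimethoxybenzaldehyde F2. The lithium acetylide 9, made from 7 as in step 5, is added at −78 °C and quenched with aq. NH4Cl to give racemic 5-[3-(benzyloxy)-4-methoxyphenyl]-1-[2-(tert-butyldimethylsilyloxy)-4,5-dimethoxyphenyl]pent-2-yn-1-ol F3; a silyl shift to the new alkoxide would be harmless. TBAF/AcOH in THF then removes the silyl group to give 20, and steps 11–13 follow unchanged.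

2. Step 8 (carbene complex). Hard O-methylation of the lithium acylchromate may be accompanied by decomposition of the electron-poor enol ether (polymerisation, hydrolysis) or by incomplete alkylation. The fallback replaces O-alkylation by O-acylation and alcoholysis; it sets out from acylchromate 16 and comes back at 17. The lithium salt 16 is exchanged with Me4NBr in water to precipitate tetramethylammonium pentacarbonyl(2-methoxyacryloyl)chromate F4, which can be isolated and stored. Acetyl bromide in CH2Cl2 at −40 °C converts it into pentacarbonyl[acetoxy(1-methoxyvinyl)carbene]chromium F5, and methanol at −40 to 0 °C exchanges the acetoxy for a methoxy group to give 17.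

3. Step 11 (MnO2 oxidation). The electron-rich 4-methoxyphenol ring may be over-oxidised towards a quinone in competition with carbinol oxidation, or the doubly activated carbinol may ionise on the oxidant surface. The fallback masks the phenol during oxidation; it sets out from 19 and comes back at 23. The phenol is acetylated (Ac2O, Et3N, DMAP cat., CH2Cl2) to racemic 2-{5-[3-(benzyloxy)-4-methoxyphenyl]-1-(tert-butyldimethylsilyloxy)pent-2-yn-1-yl}-4,5-dimethoxyphenyl acetate F6. HF·pyridine in THF/pyridine at 0 °C removes the silyl group without forming an alkoxide, so no acyl shift is expected, and gives racemic 2-{5-[3-(benzyloxy)-4-methoxyphenyl]-1-hydroxypent-2-yn-1-yl}-4,5-dimethoxyphenyl acetate F7. Dess–Martin periodinane (NaHCO3, CH2Cl2) oxidises this to 2-{5-[3-(benzyloxy)-4-methoxyphenyl]pent-2-ynoyl}-4,5-dimethoxyphenyl acetate F8. The Et2NH/EtOH conditions of step 12 then aminolyse the aryl acetate and cyclise in the same flask to 23.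

**Further compounds**

F1 | step 9 | 2-hydroxy-4,5-dimethoxybenzaldehyde | COc1cc(O)c(C=O)cc1OC
F2 | step 9 | 2-(tert-butyldimethylsilyloxy)-4,5-dimethoxybenzaldehyde | COc1cc(O[Si](C)(C)C(C)(C)C)c(C=O)cc1OC
F3 | step 9 | racemic 5-[3-(benzyloxy)-4-methoxyphenyl]-1-[2-(tert-butyldimethylsilyloxy)-4,5-dimethoxyphenyl]pent-2-yn-1-ol | COc1cc(O[Si](C)(C)C(C)(C)C)c(C(O)C#CCCc2ccc(OC)c(OCc3ccccc3)c2)cc1OC
F4 | step 8 | tetramethylammonium pentacarbonyl(2-methoxyacryloyl)chromate | C[N+](C)(C)C.[O-]C(C(=C)OC)=[Cr](=C=O)(=C=O)(=C=O)(=C=O)=C=O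
F5 | step 8 | pentacarbonyl[acetoxy(1-methoxyvinyl)carbene]chromium | CC(=O)OC(C(=C)OC)=[Cr](=C=O)(=C=O)(=C=O)(=C=O)=C=O
F6 | step 11 | racemic 2-{5-[3-(benzyloxy)-4-methoxyphenyl]-1-(tert-butyldimethylsilyloxy)pent-2-yn-1-yl}-4,5-dimethoxyphenyl acetate | COc1cc(OC(C)=O)c(C(O[Si](C)(C)C(C)(C)C)C#CCCc2ccc(OC)c(OCc3ccccc3)c2)cc1OC
F7 | step 11 | racemic 2-{5-[3-(benzyloxy)-4-methoxyphenyl]-1-hydroxypent-2-yn-1-yl}-4,5-dimethoxyphenyl acetate | COc1cc(OC(C)=O)c(C(O)C#CCCc2ccc(OC)c(OCc3ccccc3)c2)cc1OC
F8 | step 11 | 2-{5-[3-(benzyloxy)-4-methoxyphenyl]pent-2-ynoyl}-4,5-dimethoxyphenyl acetate | COc1cc(OC(C)=O)c(C(=O)C#CCCc2ccc(OC)c(OCc3ccccc3)c2)cc1OC
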